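**Retrosynthetic overview**
- The last operation is O-demethylation at C6. Until the fragment coupling the benzene ring is carried as a 2-acyl-5-methoxy-1,4-benzoquinone, so C5-OH and C8-OH arise by rearomatisation.
- The key disconnection is C3–C4 of the δ-lactone, the last ring made. The precursor is a racemic γ-aryl butenolide in which C4 is still bound to the side-chain carboxylate, and C3 is the CH2 of an O-aroylglycolic 4-nitrophenyl ester.
- Enabling feature: C5-OH is ortho to C4a, so its phenoxide can push the carboxylate off C4 to give an o-quinone methide (C5=O/C4a=C4). That carboxyl is cis to C4 on the C1′=C2′ alkene, so it can be stored as a butenolide, which fixes the E geometry and keeps the two side-chain carboxyls distinct. C3 lies between O2 and a carboxyl carbon, so a chiral isothiourea can turn it into a C(1)-ammonium enolate.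
- The precursor comes from two flat, achiral pieces: the quinone ester and a 2-silyloxyfuran (C4a–C4 bond, vinylogous Mukaiyama–Michael). The quinone derives from 2,4,5-trimethoxybenzoic acid and 4-nitrophenyl bromoacetate, the furan piece from methyl furan-3-carboxylate by singlet-oxygen dearomatisation.
- Ring order: butenolide (temporary), then the benzene ring regenerated from the quinone, then the δ-lactone, closed as the butenolide opens.

Key step: step 7

Assumption: the SMILES is read as (3S,4R), that is 3,4-trans, with an (E)-alkene (side-chain CO2H cis to C4). Locants follow isochroman-1-one numbering (C1 lactone C=O, O2, C3, C4, C4a, C5–C8, C8a), and the side chain on C4 is C1′(CO2Me)=C2′H–CO2H.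

Step 1
Reactants: 1 2,4,5-trimethoxybenzoic acid; 2 4-nitrophenyl bromoacetate
Product: 3 2-(4-nitrophenoxy)-2-oxoethyl 2,4,5-trimethoxybenzoate
Conditions: iPr2NEt, MeCN, 0 °C → rt
Reagents that add atoms: none
Why: Carboxylate O-alkylation (SN2) at the very reactive α-bromo ester carbon should outrun attack at the aryl ester carbonyl, because any mixed anhydride formed there reverts; no stereocentre is formed.

Step 2
Reactants: 3 2-(4-nitrophenoxy)-2-oxoethyl 2,4,5-trimethoxybenzoate
Product: 4 2-(4-nitrophenoxy)-2-oxoethyl 4-methoxy-3,6-dioxocyclohexa-1,4-diene-1-carboxylate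
Conditions: (NH4)2Ce(NO3)6 (2.5 equiv), MeCN/H2O, 0 °C; used without chromatography
Reagents that add atoms: water, O
Why: Cerium(IV) oxidative demethylation of the para-related C2/C5 methoxy pair (water supplies the two carbonyl oxygens) should give the p-quinone, while the C4 methoxy group stays as a vinylogous ester and the aryl ester tolerates the short, cold, acidic exposure.

Step 3
Reactants: 5 methyl furan-3-carboxylate
Product: 7 methyl 2-hydroxy-5-oxo-2,5-dihydrofuran-3-carboxylate (racemic lactol), via furan endoperoxide 6 (not isolated)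
Conditions: O2, tetraphenylporphyrin (cat.), hν (visible), iPr2NEt, CH2Cl2, −78 °C
Reagents that add atoms: dioxygen, O=O
Why: [4+2] cycloaddition of singlet oxygen to the furan and Kornblum–DeLaMare fragmentation of 6 should follow, in which the hindered base takes C5–H (less hindered and vinylogously acidified by the ester), so C5 becomes the lactone carbonyl and C2 the lactol carbon, whose racemic centre is erased in step 4.

Step 4
Reactants: 7 methyl 2-hydroxy-5-oxo-2,5-dihydrofuran-3-carboxylate
Product: 9 methyl 5-oxo-2,5-dihydrofuran-3-carboxylate, via hydroxy acid 8 (not isolated)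
Conditions: NaBH4, CeCl3·7H2O, MeOH, −40 → 0 °C; then 1 M HCl
Reagents that add atoms: none
Why: Luche 1,2-reduction of the ring-opened aldehyde tautomer gives 8, whose CH2OH and CO2H groups are cis on the alkene and close to the butenolide on acidification, with cerium(III) there to suppress conjugate hydride addition.

Step 5
Reactants: 9 methyl 5-oxo-2,5-dihydrofuran-3-carboxylate
Product: 10 methyl 5-[(trimethylsilyl)oxy]furan-3-carboxylate
Conditions: TMSOTf, Et3N, CH2Cl2, 0 °C; used crude
Reagents that add atoms: trimethylsilyl triflate, C[Si](C)(C)OS(=O)(=O)C(F)(F)F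
Why: Soft enolisation and O-silylation of a butenolide gives the aromatic 2-silyloxyfuran, helped here by the extra acidity that the ester lends to the γ-CH2 group.

Step 6
Reactants: 4 2-(4-nitrophenoxy)-2-oxoethyl 4-methoxy-3,6-dioxocyclohexa-1,4-diene-1-carboxylate; 10 methyl 5-[(trimethylsilyl)oxy]furan-3-carboxylate
Product: 12 2-(4-nitrophenoxy)-2-oxoethyl 3,6-dihydroxy-4-methoxy-2-[3-(methoxycarbonyl)-5-oxo-2,5-dihydrofuran-2-yl]benzoate (racemic), via aryl trimethylsilyl ether 11 (not isolated)
Conditions: Sc(OTf)3 (10 mol %), MeCN/CH2Cl2, −40 → −10 °C, Ar; then pH 4 buffer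
Reagents that add atoms: none
Why: This is a vinylogous Mukaiyama–Michael addition of a 2-silyloxyfuran to an acyl-activated 1,4-benzoquinone followed by enolisation to the hydroquinone, a known pairing for 2-alkoxycarbonylquinones, in which scandium chelation of the ester carbonyl and the adjacent ring carbonyl activates the only ring CH that is β to both, the methoxy group deactivates the other CH, the furan ester sits on a node of the dienol-ether HOMO so the usual γ-attack should persist, and the new stereocentre is deliberately left racemic.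

Step 7
Reactants: 12 2-(4-nitrophenoxy)-2-oxoethyl 3,6-dihydroxy-4-methoxy-2-[3-(methoxycarbonyl)-5-oxo-2,5-dihydrofuran-2-yl]benzoate (racemic)
Product: 15 (E)-3-[(3S,4R)-5,8-dihydroxy-6-methoxy-3-(methoxycarbonyl)-1-oxo-3,4-dihydro-1H-isochromen-4-yl]-4-methoxy-4-oxobut-2-enoic acid, via vinyl o-quinone methide 13 (not isolated), via cyclised 4-nitrophenyl ester 14 (not isolated)
Conditions: (2S,3R)-HyperBTM (20 mol %), iPr2NEt (2.5 equiv), CH2Cl2 (0.01 M), Ar, 0 °C → rt; then MeOH, rt; 1 M HCl work-up
Reagents that add atoms: methanol, CO
Why: Proposed new method: iPr2NEt ionises C5-OH and the phenoxide reversibly expels the lactone carboxylate from C4, so both enantiomers of 12 and any oxa-Michael ring tautomers drain into one planar vinyl o-quinone methide 13 with the side-chain acid set free and its alkene locked as E, while the isothiourea is acylated by the 4-nitrophenyl ester and the released aryloxide deprotonates C3 to the (Z)-C(1)-ammonium enolate. C3 then adds to C4 in a 6-(enolexo)-endo-trig Michael closure that rearomatises the benzene ring, 4-nitrophenoxide frees the catalyst (14), and methanol turns the active ester into the C3 methyl ester. The closest known reaction types are the isothiourea-catalysed addition of 4-nitrophenyl-ester-derived ammonium enolates to quinone methides with aryloxide turnover, alkaloid-catalysed reactions of acyloxyketene-derived ammonium enolates, and base-triggered o-quinone methide formation from o-hydroxybenzyl carboxylates or sulfones; new are the lactone leaving group, the O-aroylglycolate enolate and the intramolecular setting. C3 is controlled by the catalyst, since the 1,5-O···S-locked enolate is shielded on one face by the pseudoaxial C2 phenyl group of (2S,3R)-HyperBTM and C4 must bond to the open Si face, which gives 3S. C4 is controlled by relative topicity, since the vinyl group of 13 sits on the C5=O side (the C8a ester blocks the other side) and the bulky acylammonium end points away from the forming ring (exo), which places the C3 and C4 substituents trans and gives 4R. The step needs C3–C4 closure to beat oxa-6π closure to a 2H-chromene, carboxylate return and phenol acylation, and this is secured because the carboxylate occupies the inside position of the oxatriene terminus and retards the electrocyclisation, carboxylate return is degenerate, the six-membered closure beats seven- and eight-membered attack at the fumarate carbons, C8-OH is hydrogen-bonded to the C1 carbonyl, and high dilution suppresses intermolecular acyl transfer.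

Step 8
Reactants: 15 (E)-3-[(3S,4R)-5,8-dihydroxy-6-methoxy-3-(methoxycarbonyl)-1-oxo-3,4-dihydro-1H-isochromen-4-yl]-4-methoxy-4-oxobut-2-enoic acid
Product: 16 (E)-4-methoxy-4-oxo-3-[(3S,4R)-5,6,8-trihydroxy-3-(methoxycarbonyl)-1-oxo-3,4-dihydro-1H-isochromen-4-yl]but-2-enoic acid (target)
Conditions: BBr3 (5 equiv), CH2Cl2, −78 → 0 °C, Ar; then H2O
Reagents that add atoms: none
Why: In this Lewis-acid aryl methyl ether cleavage the boron aryloxide formed at the neighbouring C5-OH should assist demethylation at C6 well below the temperature at which methyl esters or the lactone react, and the acidic, non-enolising medium should leave C3, C4 and the E alkene untouched.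

**Compound list**
1 | 2,4,5-trimethoxybenzoic acid | COc1cc(OC)c(OC)cc1C(=O)O | starting material
2 | 4-nitrophenyl bromoacetate | O=C(CBr)Oc1ccc(cc1)[N+](=O)[O-] | starting material
3 | 2-(4-nitrophenoxy)-2-oxoethyl 2,4,5-trimethoxybenzoate | COc1cc(OC)c(OC)cc1C(=O)OCC(=O)Oc1ccc(cc1)[N+](=O)[O-] | intermediate
4 | 2-(4-nitrophenoxy)-2-oxoethyl 4-methoxy-3,6-dioxocyclohexa-1,4-diene-1-carboxylate | COC1=CC(=O)C(=CC1=O)C(=O)OCC(=O)Oc1ccc(cc1)[N+](=O)[O-] | intermediate
5 | methyl furan-3-carboxylate | COC(=O)c1ccoc1 | starting material
6 | methyl 2,3,7-trioxabicyclo[2.2.1]hept-5-ene-5-carboxylate (furan endoperoxide, racemic) | COC(=O)C1=CC2OOC1O2 | intermediate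
7 | methyl 2-hydroxy-5-oxo-2,5-dihydrofuran-3-carboxylate (racemic) | COC(=O)C1=CC(=O)OC1O | intermediate
8 | (E)-4-hydroxy-3-(methoxycarbonyl)but-2-enoic acid | COC(=O)/C(CO)=C/C(=O)O | intermediate
9 | methyl 5-oxo-2,5-dihydrofuran-3-carboxylate | COC(=O)C1=CC(=O)OC1 | intermediate
10 | methyl 5-[(trimethylsilyl)oxy]furan-3-carboxylate | COC(=O)c1coc(O[Si](C)(C)C)c1 | intermediate
11 | 6-O-trimethylsilyl ether of 12 (racemic) | COC(=O)C1=CC(=O)OC1c1c(O)c(OC)cc(O[Si](C)(C)C)c1C(=O)OCC(=O)Oc1ccc(cc1)[N+](=O)[O-] | intermediate
12 | 2-(4-nitrophenoxy)-2-oxoethyl 3,6-dihydroxy-4-methoxy-2-[3-(methoxycarbonyl)-5-oxo-2,5-dihydrofuran-2-yl]benzoate (racemic) | COC(=O)C1=CC(=O)OC1c1c(O)c(OC)cc(O)c1C(=O)OCC(=O)Oc1ccc(cc1)[N+](=O)[O-] | intermediate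
13 | vinyl o-quinone methide, drawn as free acid and 4-nitrophenyl ester; side-chain alkene E, exocyclic C4a=C4 geometry not fixed; it reacts as the catalyst-bound enolate | O=C1C(OC)=CC(O)=C(C(=O)OCC(=O)Oc2ccc(cc2)[N+](=O)[O-])C1=C/C(C(=O)OC)=C\C(=O)O | intermediate
14 | (E)-3-[(3S,4R)-5,8-dihydroxy-6-methoxy-3-(4-nitrophenoxycarbonyl)-1-oxo-3,4-dihydro-1H-isochromen-4-yl]-4-methoxy-4-oxobut-2-enoic acid | COC(=O)/C(=C/C(=O)O)[C@H]1c2c(O)c(OC)cc(O)c2C(=O)O[C@@H]1C(=O)Oc1ccc(cc1)[N+](=O)[O-] | intermediate
15 | (E)-3-[(3S,4R)-5,8-dihydroxy-6-methoxy-3-(methoxycarbonyl)-1-oxo-3,4-dihydro-1H-isochromen-4-yl]-4-methoxy-4-oxobut-2-enoic acid | COC(=O)/C(=C/C(=O)O)[C@H]1c2c(O)c(OC)cc(O)c2C(=O)O[C@@H]1C(=O)OC | intermediate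
16 | (E)-4-methoxy-4-oxo-3-[(3S,4R)-5,6,8-trihydroxy-3-(methoxycarbonyl)-1-oxo-3,4-dihydro-1H-isochromen-4-yl]but-2-enoic acid | COC(=O)/C(=C/C(=O)O)[C@H]1c2c(O)c(O)cc(O)c2C(=O)O[C@@H]1C(=O)OC | target

Total step count: 8. Longest linear sequence: 6 (steps 3, 4, 5, 6, 7, 8, from methyl furan-3-carboxylate).

**Steps most likely to fail**

**Step 7.** The ammonium enolate and the o-quinone methide are both minor, short-lived forms of the same molecule, and the aryl ester tether must also reach its less populated s-E rotamer. If these rarely coincide, several processes can take over: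
- acyl transfer to phenoxide oxygens
- oxa-6π ring closure
- oligomerisation
- epimerisation at C3 of the active ester before methanolysis

Facial selectivity may also be poor. The fallback uses known chemistry: conjugate addition of a permanently available malonate anion to an o-quinone methide generated by mild base from an o-hydroxybenzyl carboxylate under a bifunctional cinchona squaramide, followed by acidolysis and decarboxylation. It sets out from 1 and 10 and comes back at 15. Commercial tert-butyl methyl malonate is brominated (NBS, cat. Mg(ClO4)2) to tert-butyl methyl 2-bromomalonate F1. Compound 1 is O-alkylated with it (iPr2NEt, MeCN) to tert-butyl methyl 2-[(2,4,5-trimethoxybenzoyl)oxy]malonate F2. Cerium(IV) ammonium nitrate gives the quinone malonate F3. Addition of 10 as in step 6 gives the hydroquinone butenolide malonate F4. The quinine- or quinidine-derived squaramide that leads to 4R (10 mol %, CH2Cl2/aq NaHCO3) closes the lactone to the (4R) gem-diester F5, whose C3 epimers are irrelevant. TFA removes the tert-butyl group to the malonic half acid F6, which loses CO2 on warming in MeCN to give 15. C3 is then set by ketonisation with proton delivery from the side-chain acid on the face of the C4 substituent and, if needed, by equilibration toward the trans isomer.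

**Step 6.** Attack by the ester-deactivated silyloxyfuran may be sluggish or occur through its α-carbon, and redox exchange between the product hydroquinone and unreacted quinone may consume material. In the fallback the silyl/Lewis-acid manifold is left for a direct vinylogous Michael addition, a known reaction type for γ-butenolides. Butenolide 9, whose γ-CH2 is acidified by lactone and ester, is added as its far more nucleophilic furanolate to 4 under a catalytic tertiary amine, with proton transfer replacing silyl transfer. The fallback sets out from 4 and 9, makes step 5 redundant and comes back at 12. No new compound is made (F0).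

**Step 8.** A methyl ester may be lost, or the boron-bound C5 oxygen may lactonise onto the C1′ ester under the Lewis acid. The fallback is a redox detour that sets out from 15 and comes back at 16. Ag2O oxidises the hydroquinone to the methoxy-p-quinone F7, dilute aqueous acid hydrolyses its vinylogous ester to the hydroxy-p-quinone F8, and Na2S2O4 reduces this to 16.

**Further compounds**
F1 | step 7 | tert-butyl methyl 2-bromomalonate | COC(=O)C(Br)C(=O)OC(C)(C)C
F2 | step 7 | tert-butyl methyl 2-[(2,4,5-trimethoxybenzoyl)oxy]malonate | COc1cc(OC)c(OC)cc1C(=O)OC(C(=O)OC)C(=O)OC(C)(C)C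
F3 | step 7 | tert-butyl methyl 2-[(4-methoxy-3,6-dioxocyclohexa-1,4-diene-1-carbonyl)oxy]malonate | COC1=CC(=O)C(=CC1=O)C(=O)OC(C(=O)OC)C(=O)OC(C)(C)C
F4 | step 7 | tert-butyl methyl 2-({3,6-dihydroxy-4-methoxy-2-[3-(methoxycarbonyl)-5-oxo-2,5-dihydrofuran-2-yl]benzoyl}oxy)malonate (stereoisomer mixture) | COC(=O)C1=CC(=O)OC1c1c(O)c(OC)cc(O)c1C(=O)OC(C(=O)OC)C(=O)OC(C)(C)C
F5 | step 7 | (E)-3-[(4R)-3-(tert-butoxycarbonyl)-5,8-dihydroxy-6-methoxy-3-(methoxycarbonyl)-1-oxo-3,4-dihydro-1H-isochromen-4-yl]-4-methoxy-4-oxobut-2-enoic acid (C3 epimers) | COC(=O)/C(=C/C(=O)O)[C@H]1c2c(O)c(OC)cc(O)c2C(=O)OC1(C(=O)OC)C(=O)OC(C)(C)C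
F6 | step 7 | (4R)-4-[(E)-3-carboxy-1-methoxy-1-oxoprop-2-en-2-yl]-5,8-dihydroxy-6-methoxy-3-(methoxycarbonyl)-1-oxo-3,4-dihydro-1H-isochromene-3-carboxylic acid (C3 epimers) | COC(=O)/C(=C/C(=O)O)[C@H]1c2c(O)c(OC)cc(O)c2C(=O)OC1(C(=O)OC)C(=O)O
F0 | step 6 | none | none
F7 | step 8 | (E)-4-methoxy-3-[(3S,4R)-6-methoxy-3-(methoxycarbonyl)-1,5,8-trioxo-3,4,5,8-tetrahydro-1H-isochromen-4-yl]-4-oxobut-2-enoic acid | COC(=O)/C(=C/C(=O)O)[C@H]1C2=C(C(=O)C=C(OC)C2=O)C(=O)O[C@@H]1C(=O)OC
F8 | step 8 | (E)-3-[(3S,4R)-6-hydroxy-3-(methoxycarbonyl)-1,5,8-trioxo-3,4,5,8-tetrahydro-1H-isochromen-4-yl]-4-methoxy-4-oxobut-2-enoic acid | COC(=O)/C(=C/C(=O)O)[C@H]1C2=C(C(=O)C=C(O)C2=O)C(=O)O[C@@H]1C(=O)OC
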